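**Strategy.** The lower pyran ring (O1–C2–C3–C4–C4a–C8a) is disconnected to a trans-2-aryl-3-(aminomethyl)-2,3-dihydrobenzofuran. A Demjanov ring expansion shifts the A-ring carbon C4a from C3 to the exocyclic CH2, which becomes C4, while water enters at C3 with inversion: one operation gives the six-membered ring, the bare C4 methylene and the 2,3-trans 3-OH. It exploits that C3 carries OH beside an unsubstituted C4 bound to C4a, which has O1 ortho and the C7 oxygen para (strong aryl participation). The precursor comes from a sulfur-ylide [4+1] annulation of a 2-(2-nitrovinyl)phenol. The resulting flavan-3-ol serves as both halves: C4 oxidation, 4α→6 Friedel–Crafts coupling, hydrogenolysis.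

Key step: step 6

Remark (assumption): the sense of induction of the isothiocineole benzylide in the conjugate addition of step 4 is assumed, not predicted; the sulfide enantiomer that leads to (2S,3R)-9 is to be used and is drawn as (1R,4R,5R); the configuration at sulfur in 7 and 8 is not encoded.
Remark: 13 is drawn as the 4β ether expected by analogy with other flavan-3-ols; its C4 configuration is lost again in step 8.

Step 1
Reactants: 1 2,3,4-trihydroxybenzaldehyde
Product: 2 3,4-bis(benzyloxy)-2-hydroxybenzaldehyde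
Conditions: BnBr (2.1 eq), K2CO3, DMF, rt
Reagents that add atoms: benzyl bromide, BrCc1ccccc1
Why: Williamson etherification; the 2-OH is hydrogen-bonded to the aldehyde and least nucleophilic, so two equivalents of benzyl bromide should take the 4- and 3-OH.

Step 2
Reactants: 2 3,4-bis(benzyloxy)-2-hydroxybenzaldehyde; 3 nitromethane
Product: 4 5,6-bis(benzyloxy)-2-[(E)-2-nitroethenyl]phenol
Conditions: NH4OAc, AcOH, 100 °C
Reagents that add atoms: none
Why: Henry condensation with dehydration to the conjugated (E)-nitroalkene, a standard reaction of salicylaldehydes that tolerates the free phenol.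

Step 3
Reactants: 5 1,2-bis(benzyloxy)-4-(chloromethyl)benzene; 6 (1R,4R,5R)-isothiocineole
Product: 7 (1R,4R,5R)-6-[3,4-bis(benzyloxy)benzyl]-4,7,7-trimethyl-6-thiabicyclo[3.2.1]octan-6-ium tetrafluoroborate
Conditions: NaBF4, CH2Cl2/H2O, rt
Reagents that add atoms: sodium tetrafluoroborate, [Na+].F[B-](F)(F)F
Why: S-alkylation of the sulfide by the electron-rich benzylic chloride with anion exchange to the non-nucleophilic tetrafluoroborate.

Step 4
Reactants: 4 5,6-bis(benzyloxy)-2-[(E)-2-nitroethenyl]phenol; 7 sulfonium tetrafluoroborate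
Product: 9 (2S,3R)-6,7-bis(benzyloxy)-2-[3,4-bis(benzyloxy)phenyl]-3-(nitromethyl)-2,3-dihydro-1-benzofuran (trans), via sulfonium benzylide 8 (not isolated)
Conditions: Cs2CO3, MeCN, −20 °C → rt
Reagents that add atoms: none
Why: Formal [4+1] annulation of a sulfur ylide with a 2-(2-nitrovinyl)phenol, in which Michael addition of 8 is followed by 5-exo-tet displacement of the sulfide by the ortho phenoxide with inversion; the chiral sulfide should fix the face of the ylide carbon (C2, reagent control) and the anti arrangement of aryl and nitromethyl in the ring closure should give the trans isomer (C3).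

Step 5
Reactants: 9 (2S,3R)-nitromethyl dihydrobenzofuran
Product: 10 1-{(2S,3R)-6,7-bis(benzyloxy)-2-[3,4-bis(benzyloxy)phenyl]-2,3-dihydro-1-benzofuran-3-yl}methanamine
Conditions: Zn, HCl, EtOH, 0 °C → rt
Reagents that add atoms: none
Why: Dissolving-metal reduction of an aliphatic nitro group to the primary amine; benzyl ethers survive and neither stereocentre is epimerisable under these conditions.

Step 6
Reactants: 10 (2S,3R)-aminomethyl dihydrobenzofuran
Product: 12 (2R,3S)-7,8-bis(benzyloxy)-2-[3,4-bis(benzyloxy)phenyl]chroman-3-ol (2,3-trans; tetra-O-benzylmesquitol), via alkanediazonium hydrogensulfate 11 (not isolated)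
Conditions: NaNO2, aq. H2SO4, 1,4-dioxane, 0 °C → rt
Reagents that add atoms: water, O (sodium nitrite, [Na+].[O-]N=O, and sulfuric acid, OS(=O)(=O)O, leave atoms only in the non-isolated 11)
Why: Nitrosation gives the alkanediazonium ion 11, which loses N2 with participation of the A-ring carbon C3a of the dihydrobenzofuran (the future C4a; O1 ortho, benzyloxy para) to give an aryl-bridged phenonium ion that water opens at the secondary carbon: a Demjanov rearrangement, i.e. a Wagner–Meerwein 1,2-aryl shift with one-carbon ring enlargement. The closest known reaction type is the Demjanov ring expansion of aminomethyl benzocycloalkanes to the ring-enlarged alcohols. The six-membered ring is closed not by a cyclisation but by the 1,2-shift that forms C4–C4a and breaks C3–C4a, so that the ring O1–C2–C3–C3a–C7a grows by the former exocyclic carbon. C2 is untouched and keeps its geometry (its descriptor changes from S to R only through the CIP priorities); C3 is set by substrate control, because water attacks C3 anti to the departing aryl carbon (inversion), which converts the trans-dihydrobenzofuran into the 2,3-trans-flavan-3-ol. The step needs aryl migration to win over hydride or C2 shifts, substitution at CH2 and elimination, and needs opening of the bridged ion at C3 instead of CH2; the para-benzyloxy and ortho-oxygen activation of the migrating carbon, the secondary character of C3 and the relief of five-ring strain should secure this.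

Step 7
Reactants: 12 (2R,3S)-tetra-O-benzylmesquitol
Product: 13 (2R,3S,4S)-7,8-bis(benzyloxy)-2-[3,4-bis(benzyloxy)phenyl]-4-(2-ethoxyethoxy)chroman-3-ol
Conditions: DDQ, 2-ethoxyethanol, CH2Cl2, rt
Reagents that add atoms: 2-ethoxyethanol, CCOCCO
Why: DDQ abstracts hydride from C4, the benzylic position para to the 7-benzyloxy group and ortho to O1, and the alcohol traps the cation (oxidative C4 functionalisation of flavan-3-ol benzyl ethers).

Step 8
Reactants: 13 4-(2-ethoxyethoxy)flavan-3-ol; 12 (2R,3S)-tetra-O-benzylmesquitol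
Product: 14 (2R,3S,4S)-7,8-bis(benzyloxy)-2-[3,4-bis(benzyloxy)phenyl]-4-{(2R,3S)-7,8-bis(benzyloxy)-2-[3,4-bis(benzyloxy)phenyl]-3-hydroxychroman-6-yl}chroman-3-ol (octa-O-benzyl mesquitol-(4α→6)-mesquitol)
Conditions: 12 (4 eq), TMSOTf (cat.), CH2Cl2, −78 °C
Reagents that add atoms: none
Why: Lewis-acid ionisation of the C4 ether gives the benzylic cation, which C6 of 12 (ortho to 7-OBn, para to O1, the most nucleophilic and least hindered A-ring position) attacks in a Friedel–Crafts alkylation; attack anti to the 3-OH of the 2,3-trans cation should set C4 as 4α (3,4-trans), and the excess of 12 suppresses oligomerisation.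

Step 9
Reactants: 14 octa-O-benzyl dimer
Product: 15 (2R,3S,4R)-2-(3,4-dihydroxyphenyl)-4-[(2R,3S)-2-(3,4-dihydroxyphenyl)-3,7,8-trihydroxychroman-6-yl]chromane-3,7,8-triol (CNP0111710.1)
Conditions: H2 (1 atm), Pd(OH)2/C, THF/MeOH/H2O, rt
Reagents that add atoms: none
Why: Hydrogenolysis of the eight benzyl ethers under neutral conditions, which should leave the interflavan C–C bond, the pyran C2–O bonds and all five stereocentres untouched.

**Compound list**

1 | 2,3,4-trihydroxybenzaldehyde | O=Cc1ccc(O)c(O)c1O | starting material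
2 | 3,4-bis(benzyloxy)-2-hydroxybenzaldehyde | O=Cc1ccc(OCc2ccccc2)c(OCc2ccccc2)c1O | intermediate
3 | nitromethane | C[N+](=O)[O-] | starting material
4 | 5,6-bis(benzyloxy)-2-[(E)-2-nitroethenyl]phenol | [O-][N+](=O)/C=C/c1ccc(OCc2ccccc2)c(OCc2ccccc2)c1O | intermediate
5 | 1,2-bis(benzyloxy)-4-(chloromethyl)benzene | ClCc1ccc(OCc2ccccc2)c(OCc2ccccc2)c1 | starting material
6 | (1R,4R,5R)-isothiocineole, (1R,4R,5R)-4,7,7-trimethyl-6-thiabicyclo[3.2.1]octane | C[C@@H]1CC[C@@H]2C[C@H]1SC2(C)C | starting material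
7 | (1R,4R,5R)-6-[3,4-bis(benzyloxy)benzyl]-4,7,7-trimethyl-6-thiabicyclo[3.2.1]octan-6-ium tetrafluoroborate | C[C@@H]1CC[C@@H]2C[C@H]1[S+](Cc1ccc(OCc3ccccc3)c(OCc3ccccc3)c1)C2(C)C.F[B-](F)(F)F | intermediate
8 | sulfonium benzylide derived from 7 | C[C@@H]1CC[C@@H]2C[C@H]1[S+]([CH-]c1ccc(OCc3ccccc3)c(OCc3ccccc3)c1)C2(C)C | intermediate (not isolated)
9 | (2S,3R)-6,7-bis(benzyloxy)-2-[3,4-bis(benzyloxy)phenyl]-3-(nitromethyl)-2,3-dihydro-1-benzofuran | [O-][N+](=O)C[C@H]1c2ccc(OCc3ccccc3)c(OCc3ccccc3)c2O[C@@H]1c1ccc(OCc2ccccc2)c(OCc2ccccc2)c1 | intermediate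
10 | 1-{(2S,3R)-6,7-bis(benzyloxy)-2-[3,4-bis(benzyloxy)phenyl]-2,3-dihydro-1-benzofuran-3-yl}methanamine | NC[C@H]1c2ccc(OCc3ccccc3)c(OCc3ccccc3)c2O[C@@H]1c1ccc(OCc2ccccc2)c(OCc2ccccc2)c1 | intermediate
11 | {(2S,3R)-6,7-bis(benzyloxy)-2-[3,4-bis(benzyloxy)phenyl]-2,3-dihydro-1-benzofuran-3-yl}methanediazonium hydrogensulfate | N#[N+]C[C@H]1c2ccc(OCc3ccccc3)c(OCc3ccccc3)c2O[C@@H]1c1ccc(OCc2ccccc2)c(OCc2ccccc2)c1.OS(=O)(=O)[O-] | intermediate (not isolated)
12 | (2R,3S)-7,8-bis(benzyloxy)-2-[3,4-bis(benzyloxy)phenyl]chroman-3-ol | O[C@H]1Cc2ccc(OCc3ccccc3)c(OCc3ccccc3)c2O[C@@H]1c1ccc(OCc2ccccc2)c(OCc2ccccc2)c1 | intermediate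
13 | (2R,3S,4S)-7,8-bis(benzyloxy)-2-[3,4-bis(benzyloxy)phenyl]-4-(2-ethoxyethoxy)chroman-3-ol | O[C@H]1[C@@H](OCCOCC)c2ccc(OCc3ccccc3)c(OCc3ccccc3)c2O[C@@H]1c1ccc(OCc2ccccc2)c(OCc2ccccc2)c1 | intermediate
14 | octa-O-benzyl mesquitol-(4α→6)-mesquitol | c5ccccc5COc1ccc([C@H]2Oc3c(ccc(OCc5ccccc5)c3OCc5ccccc5)[C@@H](c3cc4c(c(OCc5ccccc5)c3OCc5ccccc5)O[C@H](c3ccc(OCc5ccccc5)c(OCc5ccccc5)c3)[C@@H](O)C4)[C@@H]2O)cc1OCc5ccccc5 | intermediate
15 | (2R,3S,4R)-2-(3,4-dihydroxyphenyl)-4-[(2R,3S)-2-(3,4-dihydroxyphenyl)-3,7,8-trihydroxychroman-6-yl]chromane-3,7,8-triol | Oc1ccc([C@H]2Oc3c(ccc(O)c3O)[C@@H](c3cc4c(c(O)c3O)O[C@H](c3ccc(O)c(O)c3)[C@@H](O)C4)[C@@H]2O)cc1O | target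

**Step count.** Total: 9 steps. Longest linear sequence: 8 steps (1, 2, 4, 5, 6, 7, 8, 9); step 3 is a one-step branch.

**Steps most likely to fail**

Step 6 (key step). The diazonium ion is a poorly discriminating leaving group. Loss of nitrogen may therefore be accompanied by hydride or C2 migration, direct substitution at CH2 or elimination, and the bridged ion may be opened at the primary terminus; each lowers the share of ring-expanded alcohol. The fallback sets out from 9 and comes back at 12. The nitromethyl group of 9 would be converted by a Nef reaction (NaOMe, MeOH, then buffered Oxone) into (2S,3S)-6,7-bis(benzyloxy)-2-[3,4-bis(benzyloxy)phenyl]-2,3-dihydro-1-benzofuran-3-carbaldehyde F1. This would be reduced with NaBH4 to {(2S,3R)-6,7-bis(benzyloxy)-2-[3,4-bis(benzyloxy)phenyl]-2,3-dihydro-1-benzofuran-3-yl}methanol F2 and converted with MsCl and Et3N into the corresponding methanesulfonate F3. Solvolysis of the mesylate in buffered aqueous hexafluoroisopropanol (2,6-lutidine, 40 °C) can ionise only with anchimeric assistance by the A ring. The same aryl shift and anti capture by water should then give 12 without a free diazonium or primary cation.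

Step 4. Transfer of chirality from the sulfonium benzylide may be weak in a conjugate addition, the trans selectivity may erode if the first C–C bond formation is irreversible, and O-alkylation of the nitronate may compete. The fallback sets out from 5 and 4 and comes back at 9. Chloride 5 would be converted with tetrahydrothiophene and NaBF4 into the achiral salt 1-[3,4-bis(benzyloxy)benzyl]thiolan-1-ium tetrafluoroborate F4. Annulation of this salt with 4 (Cs2CO3, MeCN) should give racemic trans-6,7-bis(benzyloxy)-2-[3,4-bis(benzyloxy)phenyl]-3-(nitromethyl)-2,3-dihydro-1-benzofuran F5. Preparative chromatography on a chiral stationary phase would then deliver the (2S,3R) enantiomer 9.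

Step 7. Hydride abstraction at C4 is slower for a 5-deoxy A ring than for phloroglucinol-type flavans. It may be overtaken by oxidation at C2–H or at the benzylic ether methylenes, or be followed by over-oxidation. The fallback sets out from 12 and comes back at 14. Acetylation (Ac2O, pyridine) would give (2R,3S)-7,8-bis(benzyloxy)-2-[3,4-bis(benzyloxy)phenyl]chroman-3-yl acetate F6. Benzylic acetoxylation with Pb(OAc)4 (benzene, 80 °C) would give the 3,4-diacetate (2R,3R)-7,8-bis(benzyloxy)-2-[3,4-bis(benzyloxy)phenyl]chromane-3,4-diyl diacetate F7 as a mixture of C4 epimers. Ionisation with BF3·OEt2 in the presence of excess 12 should proceed through the 3-acetoxonium ion, which shields the β face and directs the nucleophile to the 4α position. This would give the dimer 3-O-acetate octa-O-benzyl mesquitol-(4α→6)-mesquitol 3-acetate F8, and methanolysis (K2CO3, MeOH) would give 14.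

Further compounds

F1 | step 6 | (2S,3S)-6,7-bis(benzyloxy)-2-[3,4-bis(benzyloxy)phenyl]-2,3-dihydro-1-benzofuran-3-carbaldehyde | O=C[C@H]1c2ccc(OCc3ccccc3)c(OCc3ccccc3)c2O[C@@H]1c1ccc(OCc2ccccc2)c(OCc2ccccc2)c1
F2 | step 6 | {(2S,3R)-6,7-bis(benzyloxy)-2-[3,4-bis(benzyloxy)phenyl]-2,3-dihydro-1-benzofuran-3-yl}methanol | OC[C@H]1c2ccc(OCc3ccccc3)c(OCc3ccccc3)c2O[C@@H]1c1ccc(OCc2ccccc2)c(OCc2ccccc2)c1
F3 | step 6 | {(2S,3R)-6,7-bis(benzyloxy)-2-[3,4-bis(benzyloxy)phenyl]-2,3-dihydro-1-benzofuran-3-yl}methyl methanesulfonate | CS(=O)(=O)OC[C@H]1c2ccc(OCc3ccccc3)c(OCc3ccccc3)c2O[C@@H]1c1ccc(OCc2ccccc2)c(OCc2ccccc2)c1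
F4 | step 4 | 1-[3,4-bis(benzyloxy)benzyl]thiolan-1-ium tetrafluoroborate | c1ccccc1COc1ccc(C[S+]2CCCC2)cc1OCc1ccccc1.F[B-](F)(F)F
F5 | step 4 | racemic trans-6,7-bis(benzyloxy)-2-[3,4-bis(benzyloxy)phenyl]-3-(nitromethyl)-2,3-dihydro-1-benzofuran (both enantiomers) | [O-][N+](=O)C[C@H]1c2ccc(OCc3ccccc3)c(OCc3ccccc3)c2O[C@@H]1c1ccc(OCc2ccccc2)c(OCc2ccccc2)c1.[O-][N+](=O)C[C@@H]1c2ccc(OCc3ccccc3)c(OCc3ccccc3)c2O[C@H]1c1ccc(OCc2ccccc2)c(OCc2ccccc2)c1
F6 | step 7 | (2R,3S)-7,8-bis(benzyloxy)-2-[3,4-bis(benzyloxy)phenyl]chroman-3-yl acetate | CC(=O)O[C@H]1Cc2ccc(OCc3ccccc3)c(OCc3ccccc3)c2O[C@@H]1c1ccc(OCc2ccccc2)c(OCc2ccccc2)c1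
F7 | step 7 | (2R,3R)-7,8-bis(benzyloxy)-2-[3,4-bis(benzyloxy)phenyl]chromane-3,4-diyl diacetate (C4 epimers, C4 not encoded) | CC(=O)O[C@H]1C(OC(C)=O)c2ccc(OCc3ccccc3)c(OCc3ccccc3)c2O[C@@H]1c1ccc(OCc2ccccc2)c(OCc2ccccc2)c1
F8 | step 7 | octa-O-benzyl mesquitol-(4α→6)-mesquitol 3-acetate (acetate on the upper unit) | c5ccccc5COc1ccc([C@H]2Oc3c(ccc(OCc5ccccc5)c3OCc5ccccc5)[C@@H](c3cc4c(c(OCc5ccccc5)c3OCc5ccccc5)O[C@H](c3ccc(OCc5ccccc5)c(OCc5ccccc5)c3)[C@@H](O)C4)[C@@H]2OC(C)=O)cc1OCc5ccccc5
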